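## Retrosynthetic overview

- Last operation (one pot): the coumarin-fused 1,3-dioxin and then the tetrahydropyran are closed on a 4-chloro-3-(hydroxyalkyl)coumarin that carries a cyclopentenyl allylic benzoate, with 4-methyl-2-oxopentanal as partner. The last bond made joins the ketal carbon to the methyl-bearing allylic carbon.
- Enabling feature: the ketal carbon of the 2,9-dioxabicyclo[3.3.1]nonane is both the α-carbon of the 3-methylbutanoyl ketone and the O–C–O carbon of a dioxin fused to C-3/C-4 of the coumarin, so it is an acidic acetal C–H before the last bond exists. Its partner, the CH(CH3) of the tetrahydropyran, is allylic to the cyclopentene C=C. Together they are an enolate/π-allyl pair held 1,3-diaxially on the dioxin.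
- Cyclopentene: ring-closing metathesis after methylenation of the ketone of an anti-aldol adduct.
- The anti-aldol of an (R)-lactate-derived α-benzoyloxy ketone (side chain from an Evans alkylation) with 4-chloro-3-formyl-5-methylcoumarin sets the carbinol and ring-fusion centres. The lactate centre then serves as the allylic leaving group.
- Ring order: benzene (bought) → pyranone → cyclopentene → 1,3-dioxin → tetrahydropyran.

Key step: step 14

Remark: C-3 and C-4 are coumarin locants. The acetal carbon of the dioxin intermediates of step 14 is carried as an epimer mixture, which is immaterial because it becomes a planar enolate carbon. 2'-Hydroxy-6'-methylacetophenone is taken as a catalogue compound.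

## Route

Step 1
Reactants: 1 2'-hydroxy-6'-methylacetophenone; 2 diethyl carbonate
Product: 3 4-hydroxy-5-methylcoumarin
Conditions: NaH (3.5 equiv), toluene, 110 °C; then aq. HCl
Reagents that add atoms: none
Why: Claisen-type C-acylation of the ketone enolate by the carbonate, then lactonisation onto the phenoxide, is the standard 4-hydroxycoumarin synthesis from 2-hydroxyacetophenones.

Step 2
Reactants: 3 4-hydroxy-5-methylcoumarin
Product: 4 4-chloro-5-methyl-2-oxo-2H-chromene-3-carbaldehyde
Conditions: POCl3 (3 equiv), DMF, 0 to 60 °C; then ice/water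
Reagents that add atoms: N,N-dimethylformamide CN(C)C=O; phosphoryl chloride O=P(Cl)(Cl)Cl; water O
Why: Vilsmeier–Haack formylation at nucleophilic C-3, with exchange of the vinylogous-acid hydroxyl for chloride, is the established route to 4-chloro-3-formylcoumarins.

Step 3
Reactants: 5 (4R)-4-benzyl-3-propanoyl-1,3-oxazolidin-2-one; 6 allyl iodide
Product: 8 (4R)-4-benzyl-3-[(2S)-2-methylpent-4-enoyl]-1,3-oxazolidin-2-one, via sodium enolate 7 (not isolated)
Conditions: NaN(SiMe3)2 (1.1 equiv), THF, −78 °C; then 6 (3 equiv), −78 to −40 °C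
Reagents that add atoms: none
Why: Evans alkylation: the chelated (Z)-enolate should be allylated on the face away from the benzyl group, which sets the (S) methyl-bearing centre.

Step 4
Reactants: 8 (4R)-4-benzyl-3-[(2S)-2-methylpent-4-enoyl]-1,3-oxazolidin-2-one
Product: 9 (2S)-2-methylpent-4-en-1-ol
Conditions: LiBH4, H2O (1 equiv), Et2O, 0 °C
Reagents that add atoms: none
Why: Reductive cleavage of the N-acyl oxazolidinone gives the primary alcohol without enolising the stereocentre.

Step 5
Reactants: 9 (2S)-2-methylpent-4-en-1-ol
Product: 10 (4S)-5-bromo-4-methylpent-1-ene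
Conditions: CBr4, PPh3, CH2Cl2, 0 °C
Reagents that add atoms: tetrabromomethane BrC(Br)(Br)Br
Why: The Appel reaction substitutes at the primary carbon and leaves the stereocentre untouched.

Step 6
Reactants: 11 methyl (R)-lactate
Product: 12 (2R)-2-hydroxy-N-methoxy-N-methylpropanamide
Conditions: MeNHOMe·HCl (2.5 equiv), iPrMgCl (5 equiv), THF, −20 to 0 °C
Reagents that add atoms: N,O-dimethylhydroxylamine hydrochloride CNOC.Cl
Why: Aminolysis of the ester by the chloromagnesium amide (Weinreb amide formation) is known to proceed on lactates without racemisation.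

Step 7
Reactants: 10 (4S)-5-bromo-4-methylpent-1-ene; 12 (2R)-2-hydroxy-N-methoxy-N-methylpropanamide
Product: 15 (2R,5S)-2-hydroxy-5-methyloct-7-en-3-one, via Grignard reagent 13 (not isolated), via chloromagnesium alkoxide 14 (not isolated)
Conditions: 10, Mg, THF, 40 °C; separately 12, iPrMgCl (1.0 equiv), THF, −20 °C; then the Grignard solution (1.4 equiv), 0 °C to rt; aq. NH4Cl
Reagents that add atoms: none
Why: Weinreb ketone synthesis: the chelated tetrahedral intermediate stops at the ketone, and the hydroxyl is masked as its magnesium alkoxide so that the chiral Grignard reagent is not consumed as a base.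

Step 8
Reactants: 15 (2R,5S)-2-hydroxy-5-methyloct-7-en-3-one
Product: 16 (2R,5S)-5-methyl-3-oxooct-7-en-2-yl benzoate
Conditions: (PhCO)2O (1.5 equiv), DMAP (0.1 equiv), iPr2NEt, CH2Cl2, rt
Reagents that add atoms: benzoic anhydride O=C(OC(=O)c1ccccc1)c1ccccc1
Why: DMAP-catalysed acylation of the secondary alcohol under non-epimerising conditions installs the benzoate that directs the next step.

Step 9
Reactants: 16 (2R,5S)-5-methyl-3-oxooct-7-en-2-yl benzoate; 4 4-chloro-5-methyl-2-oxo-2H-chromene-3-carbaldehyde
Product: 18 (2R,4S,5S)-4-[(R)-(4-chloro-5-methyl-2-oxo-2H-chromen-3-yl)(hydroxy)methyl]-5-methyl-3-oxooct-7-en-2-yl benzoate, via boron enolate 17 (not isolated)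
Conditions: (c-C6H11)2BCl (1.5 equiv), Me2NEt (1.8 equiv), Et2O, −78 to 0 °C; then 4 in CH2Cl2, −78 to −25 °C; then MeOH, pH 7 buffer, H2O2, 0 °C
Reagents that add atoms: none
Why: Lactate-derived boron anti-aldol: the (E)-enol borinate reacts through a Zimmerman–Traxler chair (1,2-anti), and the benzoyloxy-bearing centre steers the aldehyde to one enolate face, which should give the (R) carbinol and the required ring-fusion centre.

Step 10
Reactants: 18 the anti-aldol adduct
Product: 19 (2R,4R,5S)-4-[(R)-(4-chloro-5-methyl-2-oxo-2H-chromen-3-yl)(hydroxy)methyl]-5-methyl-3-methylideneoct-7-en-2-yl benzoate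
Conditions: Zn, CH2Br2, TiCl4 (preformed reagent), THF/CH2Cl2, 0 °C to rt
Reagents that add atoms: dibromomethane BrCBr
Why: Takai–Lombardo methylenation is non-basic, works on hindered enolisable ketones and leaves esters, the lactone and the free hydroxyl untouched.

Step 11
Reactants: 19 the 1,1-disubstituted/terminal diene
Product: 20 (1R)-1-{(4S,5R)-5-[(R)-(4-chloro-5-methyl-2-oxo-2H-chromen-3-yl)(hydroxy)methyl]-4-methylcyclopent-1-en-1-yl}ethyl benzoate
Conditions: second-generation Grubbs catalyst RuCl2(=CHPh)(H2IMes)(PCy3) (5 mol%), CH2Cl2, 40 °C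
Reagents that add atoms: none
Why: Ring-closing metathesis to a five-membered trisubstituted alkene is favourable and tolerates the free alcohol, the benzoate and the chlorocoumarin.

Step 12
Reactants: 21 3-methylbutanoyl chloride
Product: 22 1-diazo-4-methylpentan-2-one
Conditions: Me3SiCHN2 (2 equiv), MeCN/THF, 0 °C to rt
Reagents that add atoms: trimethylsilyldiazomethane C[Si](C)(C)C=[N+]=[N-]
Why: C-acylation of the silyl diazoalkane with loss of Me3SiCl is the Arndt–Eistert-type diazoketone synthesis.

Step 13
Reactants: 22 1-diazo-4-methylpentan-2-one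
Product: 23 4-methyl-2-oxopentanal
Conditions: dimethyldioxirane (1.1 equiv, acetone solution), 0 °C; acetone removed cold; used at once
Reagents that add atoms: dimethyldioxirane CC1(C)OO1
Why: Oxygen-atom transfer to the diazo carbon with loss of N2 should give the α-ketoaldehyde under neutral, anhydrous conditions.

Step 14
Reactants: 20 the cyclopentenyl carbinol; 23 4-methyl-2-oxopentanal
Product: 27 CNP0310889.1 (target), via hemiacetal 24 (not isolated), via dioxin acetal 25 (not isolated), via potassium enolate 26 (not isolated)
Conditions: 23 (1.3 equiv), 4 Å MS, THF, rt; KN(SiMe3)2 (1.05 equiv), −78 to 0 °C; then KN(SiMe3)2 (1.3 equiv), −78 °C; Pd(PPh3)4 (10 mol%), −78 to 45 °C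
Reagents that add atoms: none
Why: Proposed new method: the hemiacetal from the carbinol of 20 and the aldehyde of 23 is deprotonated, and its alkoxide adds to C-4 of the chlorocoumarin and expels chloride (6-endo-trig addition–elimination), which closes the 1,3-dioxin; the closest known reactions are the hemiacetal-alkoxide oxa-conjugate addition that turns hydroxy enoates into 1,3-dioxane acetals and the displacement of chloride from 4-chlorocoumarins by alkoxides. The acetal C–H of 25, flanked by two oxygens and the ketone, is then removed by the second portion of base, zerovalent palladium ionises the allylic benzoate with inversion, and the enolate carbon attacks the methyl-bearing allyl terminus anti to palladium; the closest known reactions are the intramolecular Tsuji–Trost allylation of α-alkoxy ketone enolates and the ring-closing stage of palladium [3+3] annulations of centrally tethered allyl units. This second closure forms the six-membered tetrahydropyran through a chair in which the central and one terminal allyl carbon become ring atoms and the new bond is axial on the dioxin. The ketal centre can form in one sense only, because the coumarin bridge must span both bridgeheads of the 2,9-dioxabicyclo[3.3.1]nonane; the methyl-bearing centre follows from double inversion (net retention of the lactate-derived (R) configuration) and from the chair with an equatorial methyl group, and both effects point the same way. The step needs regioselectivity within the allyl unit: attack at the exocyclic terminus keeps the endocyclic cyclopentene and gives a fused ring, whereas attack at the ring terminus would build a bridged bicyclo[3.2.1] unit with an sp2 one-carbon bridge. Enolisation towards the isobutyl CH2 is unproductive, because that enolate could only close an eight-membered ring and should equilibrate to the more acidic O,O-flanked position.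

## Compound list

1 | 2'-hydroxy-6'-methylacetophenone | CC(=O)c1c(C)cccc1O | starting material
2 | diethyl carbonate | CCOC(=O)OCC | starting material
3 | 4-hydroxy-5-methylcoumarin | Cc1cccc2oc(=O)cc(O)c12 | intermediate
4 | 4-chloro-5-methyl-2-oxo-2H-chromene-3-carbaldehyde | Cc1cccc2oc(=O)c(C=O)c(Cl)c12 | intermediate
5 | (4R)-4-benzyl-3-propanoyl-1,3-oxazolidin-2-one | CCC(=O)N1[C@H](Cc2ccccc2)COC1=O | starting material
6 | allyl iodide | C=CCI | starting material
7 | sodium (Z)-enolate of 5 | C/C=C(\[O-])N1[C@H](Cc2ccccc2)COC1=O.[Na+] | intermediate (not isolated)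
8 | (4R)-4-benzyl-3-[(2S)-2-methylpent-4-enoyl]-1,3-oxazolidin-2-one | C=CC[C@H](C)C(=O)N1[C@H](Cc2ccccc2)COC1=O | intermediate
9 | (2S)-2-methylpent-4-en-1-ol | C=CC[C@H](C)CO | intermediate
10 | (4S)-5-bromo-4-methylpent-1-ene | C=CC[C@H](C)CBr | intermediate
11 | methyl (R)-lactate | C[C@@H](O)C(=O)OC | starting material
12 | (2R)-2-hydroxy-N-methoxy-N-methylpropanamide | C[C@@H](O)C(=O)N(C)OC | intermediate
13 | [(2S)-2-methylpent-4-en-1-yl]magnesium bromide | C=CC[C@H](C)C[Mg]Br | intermediate (not isolated)
14 | chloromagnesium alkoxide of 12 | C[C@@H](O[Mg]Cl)C(=O)N(C)OC | intermediate (not isolated)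
15 | (2R,5S)-2-hydroxy-5-methyloct-7-en-3-one | C[C@@H](O)C(=O)C[C@@H](C)CC=C | intermediate
16 | (2R,5S)-5-methyl-3-oxooct-7-en-2-yl benzoate | C[C@@H](OC(=O)c1ccccc1)C(=O)C[C@@H](C)CC=C | intermediate
17 | (E)-enol dicyclohexylborinate of 16 | C[C@@H](OC(=O)c1ccccc1)/C(OB(C1CCCCC1)C1CCCCC1)=C\[C@@H](C)CC=C | intermediate (not isolated)
18 | (2R,4S,5S)-4-[(R)-(4-chloro-5-methyl-2-oxo-2H-chromen-3-yl)(hydroxy)methyl]-5-methyl-3-oxooct-7-en-2-yl benzoate | Cc1cccc2oc(=O)c(c(Cl)c12)[C@H](O)[C@H]([C@@H](C)CC=C)C(=O)[C@@H](C)OC(=O)c1ccccc1 | intermediate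
19 | (2R,4R,5S)-4-[(R)-(4-chloro-5-methyl-2-oxo-2H-chromen-3-yl)(hydroxy)methyl]-5-methyl-3-methylideneoct-7-en-2-yl benzoate | Cc1cccc2oc(=O)c(c(Cl)c12)[C@H](O)[C@H]([C@@H](C)CC=C)C(=C)[C@@H](C)OC(=O)c1ccccc1 | intermediate
20 | (1R)-1-{(4S,5R)-5-[(R)-(4-chloro-5-methyl-2-oxo-2H-chromen-3-yl)(hydroxy)methyl]-4-methylcyclopent-1-en-1-yl}ethyl benzoate | Cc1cccc2oc(=O)c(c(Cl)c12)[C@H](O)[C@@H]1[C@@H](C)CC=C1[C@@H](C)OC(=O)c1ccccc1 | intermediate
21 | 3-methylbutanoyl chloride | CC(C)CC(Cl)=O | starting material
22 | 1-diazo-4-methylpentan-2-one | CC(C)CC(=O)C=[N+]=[N-] | intermediate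
23 | 4-methyl-2-oxopentanal | CC(C)CC(=O)C=O | intermediate
24 | hemiacetal of the carbinol of 20 with the aldehyde of 23 (hemiacetal carbon: both epimers) | Cc1cccc2oc(=O)c(c(Cl)c12)[C@H](OC(O)C(=O)CC(C)C)[C@@H]1[C@@H](C)CC=C1[C@@H](C)OC(=O)c1ccccc1 | intermediate (not isolated)
25 | (4R)-4-{(1R,5S)-2-[(1R)-1-(benzoyloxy)ethyl]-5-methylcyclopent-2-en-1-yl}-10-methyl-2-(3-methylbutanoyl)-4H-[1,3]dioxino[5,4-c]chromen-5-one (C-2: both epimers) | Cc1cccc2oc(=O)c3c(c12)OC(C(=O)CC(C)C)O[C@@H]3[C@@H]1[C@@H](C)CC=C1[C@@H](C)OC(=O)c1ccccc1 | intermediate (not isolated)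
26 | potassium enolate of 25 (2-alkylidene-1,3-dioxin; enolate geometry not defined) | Cc1cccc2oc(=O)c3c(c12)OC(=C([O-])CC(C)C)O[C@@H]3[C@@H]1[C@@H](C)CC=C1[C@@H](C)OC(=O)c1ccccc1.[K+] | intermediate (not isolated)
27 | CNP0310889.1 | Cc1cccc2oc(=O)c3c(c12)O[C@@]1(C(=O)CC(C)C)O[C@@H]3[C@H]2C(=CC[C@@H]2C)[C@H]1C | target

## Step count

Total steps: 14. Longest linear sequence: 9 steps (3, 4, 5, 7, 8, 9, 10, 11, 14).

## Steps most likely to fail

**Step 14 (proposed new method).**
- What may go wrong: a hydride shift within the hemiacetal alkoxide (internal Cannizzaro-type isomerisation to an α-hydroxy ester) or slow addition–elimination at the peri-hindered C-4; alkylation at the ring terminus of the allyl unit; unproductive enolisation.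

**Step 10.**
- What may go wrong: slow methylenation at a ketone flanked by two branched carbons; reductive loss of the α-benzoyloxy group or of the vinylogous chloride by zinc; Lewis-acid retro-aldol cleavage.
- Fallback: it sets out from 18 and returns at 20, bypassing 19 and step 11, by joining the ketone carbon directly to the terminal alkene. Silylation of 18 (Et3SiOTf, 2,6-lutidine) gives the triethylsilyl ether F1. A stoichiometric molybdenum alkylidene, Mo(=CHCMe2Ph)(=N-2,6-iPr2C6H3)[OCMe(CF3)2]2 in benzene at rt, first undergoes metathesis with the terminal alkene and then olefinates the ketone intramolecularly, giving the cyclopentene F2. HF·pyridine removes the silyl group to give 20.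

**Step 13.**
- What may go wrong: evaporative loss of the volatile dicarbonyl, hydration and self-aldol oligomerisation on concentration, or over-oxidation. Any water carried forward would hydrolyse the vinylogous chloride in step 14.
- Fallback: it replaces 21 and 22 by commercial ethyl diethoxyacetate and returns at 23, using a storable acetal as the reservoir. Isobutylmagnesium bromide adds once to ethyl diethoxyacetate (THF, −78 °C) to give 1,1-diethoxy-4-methylpentan-2-one F3. Hydrolysis with aqueous HCl in acetone, then distillation of the hydrate from P2O5, gives monomeric 23.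

## Further compounds

F1 | step 10 | triethylsilyl ether of 18 | Cc1cccc2oc(=O)c(c(Cl)c12)[C@H](O[Si](CC)(CC)CC)[C@H]([C@@H](C)CC=C)C(=O)[C@@H](C)OC(=O)c1ccccc1
F2 | step 10 | triethylsilyl ether of 20 | Cc1cccc2oc(=O)c(c(Cl)c12)[C@H](O[Si](CC)(CC)CC)[C@@H]1[C@@H](C)CC=C1[C@@H](C)OC(=O)c1ccccc1
F3 | step 13 | 1,1-diethoxy-4-methylpentan-2-one | CCOC(OCC)C(=O)CC(C)C
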